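Retrosynthesis (tetralin numbering, C1 = diarylmethine): first the C3–OH and CH2–OH bonds are cut (dihydroxylation of a C3 exocyclic methylene), then the C1–C8a bond of the cyclohexane ring (opening of a benzylic glycidic ester by the guaiacyl ring), then the C2–C3 bond (aryl propynol plus alkenyl Grignard reagent).
Forward: two benzyl-protected arene fragments are joined to an (E)-dienol, its trisubstituted alkene is epoxidised and oxidised to the glycidic benzyl ester, the carbocyclic ring of the tetralin is closed last, and osmylation plus global hydrogenolysis finish the synthesis.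
Enabling feature: C1 carries the pyrogallol ring next to the hydroxylated C2 (a 1-aryl-2-hydroxy unit, i.e. an opened benzylic epoxide), and C8a of the guaiacyl ring lies para to the C6 methoxy group, so this ring is a built-in nucleophile for C1.
Stereochemistry: C1 and C2 come from a Sharpless epoxide (reagent control) with inversion at C1 in the ring closure; C3 is set by substrate control (osmylation anti to the C2 hydroxyl).
Protection: aryl benzyl ethers and a benzyl ester only, all removed in the last step.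

Key step: step 8

Remark: the target is taken to persist as the open hydroxy acid, because its trans-disposed CO2H and CH2OH groups could only form a strained trans-fused lactone.

Step 1
Reactants: 1 3,4,5-tris(benzyloxy)benzaldehyde
Product: 2 1,2,3-tris(benzyloxy)-5-(2,2-dibromoethenyl)benzene
Conditions: CBr4, PPh3, CH2Cl2, 0 °C
Reagents that add atoms: carbon tetrabromide, BrC(Br)(Br)Br
Why: Dibromo-olefination (first stage of the Corey–Fuchs sequence) of an unhindered, non-enolisable aryl aldehyde should proceed cleanly, and no stereocentre is formed.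

Step 2
Reactants: 2 1,2,3-tris(benzyloxy)-5-(2,2-dibromoethenyl)benzene
Product: 4 3-[3,4,5-tris(benzyloxy)phenyl]prop-2-yn-1-ol, via lithium acetylide 3 (not isolated)
Conditions: n-BuLi (2.2 equiv), THF, −78 °C; (CH2O)n, −78 °C → rt; aq. NH4Cl
Reagents that add atoms: formaldehyde (as paraformaldehyde), C=O
Why: In the second stage of the Corey–Fuchs reaction, bromine–lithium exchange and 1,2-shift give the lithium acetylide, which formaldehyde hydroxymethylates to the propargylic alcohol, the aryl benzyl ethers being inert to n-BuLi at −78 °C.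

Step 3
Reactants: 5 1-(benzyloxy)-4-bromo-2-methoxybenzene; 6 2,3-dibromoprop-1-ene
Product: 8 1-(benzyloxy)-4-(2-bromoprop-2-en-1-yl)-2-methoxybenzene, via arylmagnesium bromide 7 (not isolated)
Conditions: Mg, THF, reflux; then 6, CuI (5 mol %), THF, 0 °C → rt
Reagents that add atoms: none
Why: Copper-catalysed allylic substitution of an aryl Grignard reagent on the allylic C–Br bond of 2,3-dibromopropene (the vinylic bromide is inert) should give the 2-bromoallyl arene.

Step 4
Reactants: 8 1-(benzyloxy)-4-(2-bromoprop-2-en-1-yl)-2-methoxybenzene; 4 3-[3,4,5-tris(benzyloxy)phenyl]prop-2-yn-1-ol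
Product: 12 (2E)-2-{3-[4-(benzyloxy)-3-methoxyphenyl]prop-1-en-2-yl}-3-[3,4,5-tris(benzyloxy)phenyl]prop-2-en-1-ol, via alkenylmagnesium bromide 9 (not isolated), via chloromagnesium alkoxide 10 (not isolated), via oxamagnesole chelate 11 (not isolated)
Conditions: 8, Mg, THF, 45 °C; 4, i-PrMgCl (1.0 equiv), THF, 0 °C; combine (2 equiv of 9), toluene/THF, 80 °C; aq. NH4Cl
Reagents that add atoms: none
Why: In this hydroxyl-directed anti-carbomagnesiation of a propargylic alcohol the magnesium alkoxide delivers the alkenyl Grignard reagent to the proximal alkyne carbon through a five-membered chelate, so that after protonation the aryl and the new alkenyl group are cis and H is cis to CH2OH, i.e. the required (E)-dienol.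

Step 5
Reactants: 12 (2E)-2-{3-[4-(benzyloxy)-3-methoxyphenyl]prop-1-en-2-yl}-3-[3,4,5-tris(benzyloxy)phenyl]prop-2-en-1-ol
Product: 13 [(2S,3S)-2-{3-[4-(benzyloxy)-3-methoxyphenyl]prop-1-en-2-yl}-3-[3,4,5-tris(benzyloxy)phenyl]oxiran-2-yl]methanol (aryl trans to CH2OH)
Conditions: Ti(Oi-Pr)4 (10 mol %), L-(+)-DIPT (12 mol %), t-BuOOH, 4 Å MS, CH2Cl2, −25 °C
Reagents that add atoms: tert-butyl hydroperoxide, CC(C)(C)OO
Why: Sharpless asymmetric epoxidation is directed by the primary allylic hydroxyl to its own trisubstituted alkene (the 1,1-disubstituted alkene is only homoallylic), and with L-(+)-tartrate should deliver oxygen to the face that gives the (2S,3S)-epoxy alcohol, as with (E)-cinnamyl alcohols, so both epoxide stereocentres arise under reagent control.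

Step 6
Reactants: 13 [(2S,3S)-2-{3-[4-(benzyloxy)-3-methoxyphenyl]prop-1-en-2-yl}-3-[3,4,5-tris(benzyloxy)phenyl]oxiran-2-yl]methanol
Product: 14 (2R,3S)-2-{3-[4-(benzyloxy)-3-methoxyphenyl]prop-1-en-2-yl}-3-[3,4,5-tris(benzyloxy)phenyl]oxirane-2-carbaldehyde
Conditions: Dess–Martin periodinane, NaHCO3, CH2Cl2, 0 °C → rt
Reagents that add atoms: none
Why: Buffered Dess–Martin oxidation should convert the primary alcohol into the aldehyde without opening the acid-sensitive aryl epoxide, and the quaternary α-carbon cannot epimerise (the change from 2S to 2R is only a change of CIP priorities).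

Step 7
Reactants: 14 (2R,3S)-2-{3-[4-(benzyloxy)-3-methoxyphenyl]prop-1-en-2-yl}-3-[3,4,5-tris(benzyloxy)phenyl]oxirane-2-carbaldehyde
Product: 16 benzyl (2R,3S)-2-{3-[4-(benzyloxy)-3-methoxyphenyl]prop-1-en-2-yl}-3-[3,4,5-tris(benzyloxy)phenyl]oxirane-2-carboxylate, via glycidic acid 15 (not isolated)
Conditions: NaClO2, NaH2PO4, 2-methyl-2-butene, t-BuOH/H2O, 0 °C; then BnBr, K2CO3, DMF, 0 °C → rt
Reagents that add atoms: sodium chlorite, [Na+].[O-]Cl=O; benzyl bromide, BrCc1ccccc1
Why: Pinnick oxidation with 2-methyl-2-butene as hypochlorite scavenger (sparing the alkene and the electron-rich arenes) should give the glycidic acid, which is alkylated at once as its carboxylate with benzyl bromide (SN2) to avoid decarboxylative epoxide opening, the benzyl ester being chosen so that it leaves in the final hydrogenolysis.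

Step 8
Reactants: 16 benzyl (2R,3S)-2-{3-[4-(benzyloxy)-3-methoxyphenyl]prop-1-en-2-yl}-3-[3,4,5-tris(benzyloxy)phenyl]oxirane-2-carboxylate
Product: 17 benzyl (1S,2S)-7-(benzyloxy)-2-hydroxy-6-methoxy-3-methylidene-1-[3,4,5-tris(benzyloxy)phenyl]-1,2,3,4-tetrahydronaphthalene-2-carboxylate
Conditions: BF3·OEt2 (0.3 equiv), CH2Cl2, −78 → −40 °C; aq. NaHCO3
Reagents that add atoms: none
Why: BF3 coordinates the epoxide oxygen (assisted by the ester carbonyl), the benzylic C–O bond (oxirane C3, the future C1) lengthens, the guaiacyl ring attacks this carbon through its position para to the methoxy group, and rearomatisation leaves the tertiary C2 hydroxyl. The closest known reaction type is the intramolecular Friedel–Crafts epoxy–arene cyclisation of trans-aryl epoxides, which gives trans-4-aryl-3-hydroxy benzo-fused six-membered rings. The cyclohexane ring of the tetralin is closed in a 6-endo-tet mode at the benzylic epoxide carbon. The new stereocentre C1 is set by anti (SN2-like) opening, i.e. inversion of the (3S) epoxide carbon from step 5, which places the aryl group cis to the C2 hydroxyl and trans to the ester, while C2 keeps the configuration fixed in step 5. The step needs regioselectivity (C1 and not C2; para and not ortho to OMe), secured by the electron-rich 3,4,5-tris(benzyloxy)phenyl group at C1, by the ester at C2, which destabilises positive charge there and disfavours the 5-exo path, and by the crowding of the position between CH2 and OMe. Should partial ionisation intervene, the same diastereomer is still expected, because the aryl group prefers the pseudo-equatorial position anti to the larger C2 substituent.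

Step 9
Reactants: 17 benzyl (1S,2S)-7-(benzyloxy)-2-hydroxy-6-methoxy-3-methylidene-1-[3,4,5-tris(benzyloxy)phenyl]-1,2,3,4-tetrahydronaphthalene-2-carboxylate
Product: 18 benzyl (1S,2S,3R)-7-(benzyloxy)-2,3-dihydroxy-3-(hydroxymethyl)-6-methoxy-1-[3,4,5-tris(benzyloxy)phenyl]-1,2,3,4-tetrahydronaphthalene-2-carboxylate
Conditions: OsO4 (5 mol %), NMO, acetone/H2O, 0 °C → rt
Reagents that add atoms: osmium tetroxide (catalytic oxygen carrier), O=[Os](=O)(=O)=O; N-methylmorpholine N-oxide, C[N+]1([O-])CCOCC1; water, O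
Why: Upjohn dihydroxylation of the exocyclic 1,1-disubstituted alkene should occur anti to the adjacent pseudo-axial C2 hydroxyl (the usual anti preference in osmylation of allylic alcohols) and away from the C1 aryl group, setting C3 as R with the new tertiary hydroxyl trans to the C2 hydroxyl.

Step 10
Reactants: 18 benzyl (1S,2S,3R)-7-(benzyloxy)-2,3-dihydroxy-3-(hydroxymethyl)-6-methoxy-1-[3,4,5-tris(benzyloxy)phenyl]-1,2,3,4-tetrahydronaphthalene-2-carboxylate
Product: 19 (1S,2S,3R)-2,3,7-trihydroxy-3-(hydroxymethyl)-6-methoxy-1-(3,4,5-trihydroxyphenyl)-1,2,3,4-tetrahydronaphthalene-2-carboxylic acid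
Conditions: H2 (1 atm), 10% Pd/C, THF/MeOH, rt
Reagents that add atoms: none
Why: Hydrogenolysis over palladium should cleave the four aryl benzyl ethers and the benzyl ester in one neutral operation, since the skeleton has no benzylic C–O bond and base is avoided because of the air-sensitive pyrogallol unit.

Compound list
1 | 3,4,5-tris(benzyloxy)benzaldehyde | O=Cc1cc(OCc2ccccc2)c(OCc2ccccc2)c(OCc2ccccc2)c1 | starting material
2 | 1,2,3-tris(benzyloxy)-5-(2,2-dibromoethenyl)benzene | BrC(Br)=Cc1cc(OCc2ccccc2)c(OCc2ccccc2)c(OCc2ccccc2)c1 | intermediate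
3 | lithium [3,4,5-tris(benzyloxy)phenyl]acetylide | [Li]C#Cc1cc(OCc2ccccc2)c(OCc2ccccc2)c(OCc2ccccc2)c1 | intermediate
4 | 3-[3,4,5-tris(benzyloxy)phenyl]prop-2-yn-1-ol | OCC#Cc1cc(OCc2ccccc2)c(OCc2ccccc2)c(OCc2ccccc2)c1 | intermediate
5 | 1-(benzyloxy)-4-bromo-2-methoxybenzene | COc1cc(Br)ccc1OCc1ccccc1 | starting material
6 | 2,3-dibromoprop-1-ene | BrCC(Br)=C | starting material
7 | [4-(benzyloxy)-3-methoxyphenyl]magnesium bromide | COc1cc([Mg]Br)ccc1OCc1ccccc1 | intermediate
8 | 1-(benzyloxy)-4-(2-bromoprop-2-en-1-yl)-2-methoxybenzene | COc1cc(CC(Br)=C)ccc1OCc1ccccc1 | intermediate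
9 | {3-[4-(benzyloxy)-3-methoxyphenyl]prop-1-en-2-yl}magnesium bromide | COc1cc(CC(=C)[Mg]Br)ccc1OCc1ccccc1 | intermediate
10 | chloromagnesium 3-[3,4,5-tris(benzyloxy)phenyl]prop-2-yn-1-olate | Cl[Mg]OCC#Cc1cc(OCc2ccccc2)c(OCc2ccccc2)c(OCc2ccccc2)c1 | intermediate
11 | 4-{3-[4-(benzyloxy)-3-methoxyphenyl]prop-1-en-2-yl}-3-[3,4,5-tris(benzyloxy)phenyl]-2,5-dihydro-1,2-oxamagnesole (cyclic alkenylmagnesium alkoxide) | C=C(Cc1ccc(OCc2ccccc2)c(OC)c1)C1=C(c2cc(OCc3ccccc3)c(OCc3ccccc3)c(OCc3ccccc3)c2)[Mg]OC1 | intermediate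
12 | (2E)-2-{3-[4-(benzyloxy)-3-methoxyphenyl]prop-1-en-2-yl}-3-[3,4,5-tris(benzyloxy)phenyl]prop-2-en-1-ol | OC/C(=C/c1cc(OCc2ccccc2)c(OCc2ccccc2)c(OCc2ccccc2)c1)C(=C)Cc1ccc(OCc2ccccc2)c(OC)c1 | intermediate
13 | [(2S,3S)-2-{3-[4-(benzyloxy)-3-methoxyphenyl]prop-1-en-2-yl}-3-[3,4,5-tris(benzyloxy)phenyl]oxiran-2-yl]methanol | O1[C@@H](c2cc(OCc3ccccc3)c(OCc3ccccc3)c(OCc3ccccc3)c2)[C@@]1(CO)C(=C)Cc1ccc(OCc2ccccc2)c(OC)c1 | intermediate
14 | (2R,3S)-2-{3-[4-(benzyloxy)-3-methoxyphenyl]prop-1-en-2-yl}-3-[3,4,5-tris(benzyloxy)phenyl]oxirane-2-carbaldehyde | O1[C@@H](c2cc(OCc3ccccc3)c(OCc3ccccc3)c(OCc3ccccc3)c2)[C@@]1(C=O)C(=C)Cc1ccc(OCc2ccccc2)c(OC)c1 | intermediate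
15 | (2R,3S)-2-{3-[4-(benzyloxy)-3-methoxyphenyl]prop-1-en-2-yl}-3-[3,4,5-tris(benzyloxy)phenyl]oxirane-2-carboxylic acid | O1[C@@H](c2cc(OCc3ccccc3)c(OCc3ccccc3)c(OCc3ccccc3)c2)[C@@]1(C(=O)O)C(=C)Cc1ccc(OCc2ccccc2)c(OC)c1 | intermediate
16 | benzyl (2R,3S)-2-{3-[4-(benzyloxy)-3-methoxyphenyl]prop-1-en-2-yl}-3-[3,4,5-tris(benzyloxy)phenyl]oxirane-2-carboxylate | O1[C@@H](c2cc(OCc3ccccc3)c(OCc3ccccc3)c(OCc3ccccc3)c2)[C@@]1(C(=O)OCc1ccccc1)C(=C)Cc1ccc(OCc2ccccc2)c(OC)c1 | intermediate
17 | benzyl (1S,2S)-7-(benzyloxy)-2-hydroxy-6-methoxy-3-methylidene-1-[3,4,5-tris(benzyloxy)phenyl]-1,2,3,4-tetrahydronaphthalene-2-carboxylate | COc1cc2c(cc1OCc1ccccc1)[C@H](c1cc(OCc3ccccc3)c(OCc3ccccc3)c(OCc3ccccc3)c1)[C@@](O)(C(=O)OCc1ccccc1)C(=C)C2 | intermediate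
18 | benzyl (1S,2S,3R)-7-(benzyloxy)-2,3-dihydroxy-3-(hydroxymethyl)-6-methoxy-1-[3,4,5-tris(benzyloxy)phenyl]-1,2,3,4-tetrahydronaphthalene-2-carboxylate | COc1cc2c(cc1OCc1ccccc1)[C@H](c1cc(OCc3ccccc3)c(OCc3ccccc3)c(OCc3ccccc3)c1)[C@@](O)(C(=O)OCc1ccccc1)[C@](O)(CO)C2 | intermediate
19 | (1S,2S,3R)-2,3,7-trihydroxy-3-(hydroxymethyl)-6-methoxy-1-(3,4,5-trihydroxyphenyl)-1,2,3,4-tetrahydronaphthalene-2-carboxylic acid | COc1cc2c(cc1O)[C@H](c1cc(O)c(O)c(O)c1)[C@@](O)(C(=O)O)[C@](O)(CO)C2 | target

Total step count: 10. Longest linear sequence: 9 steps (steps 1, 2, 4, 5, 6, 7, 8, 9, 10, from 1 to 19).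

Steps most likely to fail

Step 8 (key ring closure). Ionisation may outrun the arene attack, leading to 1,2-shift of the benzyloxycarbonyl group (Meinwald-type rearrangement), allylic ionisation at C2, or acid-induced migration of the exocyclic double bond into conjugation. The fallback moves the ring closure to the alcohol oxidation level, where no acyl group can migrate. It sets out from epoxy alcohol 13, which is cyclised with BF3·OEt2 in CH2Cl2 at −78 °C; the free hydroxymethyl group chelates the Lewis acid and opening occurs at the benzylic carbon with inversion, as is usual for 2,3-epoxy alcohols. This should give (1S,2S)-7-(benzyloxy)-2-(hydroxymethyl)-6-methoxy-3-methylidene-1-[3,4,5-tris(benzyloxy)phenyl]-1,2,3,4-tetrahydronaphthalen-2-ol F1. Selective oxidation of the primary hydroxyl of this 1,2-diol (TEMPO cat., PhI(OAc)2, MeCN/H2O) should give (1S,2S)-7-(benzyloxy)-2-hydroxy-6-methoxy-3-methylidene-1-[3,4,5-tris(benzyloxy)phenyl]-1,2,3,4-tetrahydronaphthalene-2-carboxylic acid F2. O-Alkylation with benzyl bromide (K2CO3, DMF) comes back to the route at 17.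

Step 4 (carbomagnesiation). The hindered 1-substituted alkenyl Grignard reagent may add too slowly to the alkynol alkoxide, so that thermal decay and protonation of the reagent compete and conversion stays incomplete. The fallback builds the same diene by cross-coupling and sets out from 1 and 8. Wittig olefination of 1 with the bromo ylide generated from Ph3P=CHCO2Me and NBS (CH2Cl2, −20 °C → rt) should give methyl (2Z)-2-bromo-3-[3,4,5-tris(benzyloxy)phenyl]prop-2-enoate F3. Miyaura borylation of 8 (B2pin2, PdCl2(PPh3)2, PPh3, KOPh, toluene, 50 °C) should give 2-{3-[4-(benzyloxy)-3-methoxyphenyl]prop-1-en-2-yl}-4,4,5,5-tetramethyl-1,3,2-dioxaborolane F4. Suzuki–Miyaura coupling of F3 with F4 (Pd(PPh3)4, K3PO4, dioxane/H2O, 80 °C) proceeds with retention of alkene geometry and should give methyl (2E)-2-{3-[4-(benzyloxy)-3-methoxyphenyl]prop-1-en-2-yl}-3-[3,4,5-tris(benzyloxy)phenyl]prop-2-enoate F5. Reduction with DIBAL-H (CH2Cl2, −78 °C) comes back to the route at 12.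

Step 9 (dihydroxylation). Facial selectivity may be poor: attack of the osmium reagent syn to the C2 hydroxyl would give the C3 epimer. The fallback reaches the same configuration by two stereodefined events and sets out from 17. Hydroxyl-directed epoxidation (VO(acac)2, t-BuOOH, CH2Cl2, 0 °C) delivers oxygen syn to the C2 hydroxyl and should give benzyl (1S,2S,3S)-7-(benzyloxy)-2-hydroxy-6-methoxy-1-[3,4,5-tris(benzyloxy)phenyl]-1,4-dihydro-2H-spiro[naphthalene-3,2'-oxirane]-2-carboxylate F6 (oxirane oxygen cis to the C2 hydroxyl). Acid-catalysed hydrolysis (cat. HClO4, THF/H2O, 0 °C) then opens the epoxide at the tertiary spiro carbon with inversion, placing the new hydroxyl trans to the C2 hydroxyl, and comes back to the route at 18.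

Further compounds
F1 | step 8 | (1S,2S)-7-(benzyloxy)-2-(hydroxymethyl)-6-methoxy-3-methylidene-1-[3,4,5-tris(benzyloxy)phenyl]-1,2,3,4-tetrahydronaphthalen-2-ol | COc1cc2c(cc1OCc1ccccc1)[C@H](c1cc(OCc3ccccc3)c(OCc3ccccc3)c(OCc3ccccc3)c1)[C@@](O)(CO)C(=C)C2
F2 | step 8 | (1S,2S)-7-(benzyloxy)-2-hydroxy-6-methoxy-3-methylidene-1-[3,4,5-tris(benzyloxy)phenyl]-1,2,3,4-tetrahydronaphthalene-2-carboxylic acid | COc1cc2c(cc1OCc1ccccc1)[C@H](c1cc(OCc3ccccc3)c(OCc3ccccc3)c(OCc3ccccc3)c1)[C@@](O)(C(=O)O)C(=C)C2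
F3 | step 4 | methyl (2Z)-2-bromo-3-[3,4,5-tris(benzyloxy)phenyl]prop-2-enoate | COC(=O)/C(Br)=C/c1cc(OCc2ccccc2)c(OCc2ccccc2)c(OCc2ccccc2)c1
F4 | step 4 | 2-{3-[4-(benzyloxy)-3-methoxyphenyl]prop-1-en-2-yl}-4,4,5,5-tetramethyl-1,3,2-dioxaborolane | COc1cc(CC(=C)B2OC(C)(C)C(C)(C)O2)ccc1OCc1ccccc1
F5 | step 4 | methyl (2E)-2-{3-[4-(benzyloxy)-3-methoxyphenyl]prop-1-en-2-yl}-3-[3,4,5-tris(benzyloxy)phenyl]prop-2-enoate | COC(=O)/C(=C/c1cc(OCc2ccccc2)c(OCc2ccccc2)c(OCc2ccccc2)c1)C(=C)Cc1ccc(OCc2ccccc2)c(OC)c1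
F6 | step 9 | benzyl (1S,2S,3S)-7-(benzyloxy)-2-hydroxy-6-methoxy-1-[3,4,5-tris(benzyloxy)phenyl]-1,4-dihydro-2H-spiro[naphthalene-3,2'-oxirane]-2-carboxylate | COc1cc2c(cc1OCc1ccccc1)[C@H](c1cc(OCc3ccccc3)c(OCc3ccccc3)c(OCc3ccccc3)c1)[C@@](O)(C(=O)OCc1ccccc1)[C@@]4(CO4)C2
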